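**Plan**

- Retrosynthesis: cut the aryl ether O–CH2 bond (Mitsunobu), then the two oxirane C–O bonds (asymmetric epoxidation of an E-allylic alcohol), then the C3–OH bond of the lactone (enolate oxygenation). Next cut the lactone C3–C4 bond at the butenolide oxidation level (ring-closing metathesis), the ester C–O bond, and last the chain bonds made by alkyne carboalumination/hydroxymethylation and by alkynyl opening of an epoxide.
- Forward order: the seven-carbon chain is joined first from (R)-epichlorohydrin and an acetylene, the five-membered lactone is closed next, the oxirane follows, and the coumarin is attached last.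
- Enabling feature: in the lactone (O1, C2 carbonyl, C3 carbinol, C4 methylene, C5 methine) the ring oxygen already sits on the only secondary carbinol carbon, C5, and C3/C4 are adjacent ring atoms. One oxidation level up, C3=C4 is the union of a methacrylate α-carbon with the CH of a vinyl group on C5.
- The planar C3 made in that closure is then reduced and hydroxylated under control of C5, which removes the extra unsaturation.
- Stereochemistry: C5 is bought with (R)-epichlorohydrin; the C3 tertiary carbinol is relayed from C5 (oxygen enters the lactone enolate anti to the C5 side chain); the E alkene comes from syn-carboalumination; the (2R,3R)-oxirane is set by reagent control with D-(−)-diethyl tartrate.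

Key step: step 7

Remark: 7-hydroxy-8-methoxycoumarin is taken as a purchasable phenol, and the saturated lactone of step 8 is carried as a mixture of epimers at its methyl-bearing carbon because that centre is planarised in step 9.

**Route**

Step 1
Reactants: 1 (R)-epichlorohydrin; 2 (trimethylsilyl)acetylene
Product: 4 (2R)-1-chloro-5-(trimethylsilyl)pent-4-yn-2-ol, via lithium (trimethylsilyl)acetylide 3 (not isolated)
Conditions: 2, n-BuLi, THF, −78 °C; BF3·OEt2; then 1, −78 °C; aq. NH4Cl
Reagents that add atoms: none
Why: Yamaguchi–Hirao alkynylation, in which the BF3-activated epoxide is opened by the alkynyl nucleophile at the unsubstituted ring CH2 (SN2), so the stereocentre of 1 is not touched and the primary chloride survives at low temperature.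

Step 2
Reactants: 4 (2R)-1-chloro-5-(trimethylsilyl)pent-4-yn-2-ol
Product: 6 (3R)-6-(trimethylsilyl)hex-1-en-5-yn-3-ol, via terminal epoxide 5 (not isolated)
Conditions: Me3S+ I− (4 equiv), n-BuLi (3.8 equiv), THF, −20 °C → rt
Reagents that add atoms: trimethylsulfonium iodide, C[S+](C)C.[I-]
Why: Sulfonium-ylide one-carbon homologation: the ylide first acts as base to close the chlorohydrin to the epoxide, then opens it at CH2, and the β-alkoxy sulfonium eliminates dimethyl sulfide to give the vinyl carbinol without breaking any bond to the stereocentre.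

Step 3
Reactants: 6 (3R)-6-(trimethylsilyl)hex-1-en-5-yn-3-ol
Product: 7 (3R)-hex-1-en-5-yn-3-ol
Conditions: K2CO3 (0.2 equiv), MeOH, rt; careful concentration (volatile product)
Reagents that add atoms: none
Why: Methoxide-mediated protodesilylation of a C-silyl alkyne, which is selective for the sp C–Si bond and leaves the allylic alcohol untouched.

Step 4
Reactants: 7 (3R)-hex-1-en-5-yn-3-ol
Product: 9 (2E,5R)-3-methylhepta-2,6-diene-1,5-diol, via alkenylalane 8 (not isolated)
Conditions: AlMe3 (3 equiv), Cp2ZrCl2 (0.25 equiv), CH2Cl2, 0 °C → rt; volatiles removed; n-BuLi, THF/hexane, −78 °C; (CH2O)n, → rt; 1 M HCl, 0 °C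
Reagents that add atoms: trimethylaluminium, C[Al](C)C; paraformaldehyde (formaldehyde unit), C=O
Why: Negishi zirconium-catalysed carboalumination adds CH3 and Al syn across the terminal alkyne with methyl on the internal carbon, and the derived lithium alanate is hydroxymethylated with retention, so CH2OH ends trans to the chain CH2 (E) while the monosubstituted alkene and the carbinol centre are not involved.

Step 5
Reactants: 9 (2E,5R)-3-methylhepta-2,6-diene-1,5-diol
Product: 10 (3R,5E)-7-{[tert-butyl(dimethyl)silyl]oxy}-5-methylhepta-1,5-dien-3-ol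
Conditions: TBSCl (1.05 equiv), imidazole, CH2Cl2, −20 → 0 °C
Reagents that add atoms: tert-butyldimethylsilyl chloride, CC(C)(C)[Si](C)(C)Cl
Why: Sterically controlled silylation, in which the bulky silyl chloride should react at the primary allylic hydroxyl well before the secondary one.

Step 6
Reactants: 10 (3R,5E)-7-{[tert-butyl(dimethyl)silyl]oxy}-5-methylhepta-1,5-dien-3-ol; 11 methacryloyl chloride
Product: 12 (3R,5E)-7-{[tert-butyl(dimethyl)silyl]oxy}-5-methylhepta-1,5-dien-3-yl 2-methylprop-2-enoate
Conditions: 11, Et3N, DMAP (cat.), CH2Cl2, 0 °C → rt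
Reagents that add atoms: none
Why: DMAP-catalysed O-acylation of the secondary alcohol, which installs the lactone's C2, C3 and 3-methyl carbons on the C5 oxygen without touching the stereocentre.

Step 7
Reactants: 12 (3R,5E)-7-{[tert-butyl(dimethyl)silyl]oxy}-5-methylhepta-1,5-dien-3-yl 2-methylprop-2-enoate
Product: 13 (5R)-5-[(2E)-4-{[tert-butyl(dimethyl)silyl]oxy}-2-methylbut-2-en-1-yl]-3-methylfuran-2(5H)-one
Conditions: second-generation Grubbs catalyst (5 mol %), CH2Cl2 (5 mM), reflux
Reagents that add atoms: none
Why: Ring-closing olefin metathesis: the ruthenium alkylidene exchanges onto the unhindered vinyl group of 12, adds [2+2] to the tethered methacrylate C=C, and cycloreversion of the ruthenacyclobutane joins C3 to C4 of the lactone with loss of ethylene. The closest known reaction type is the ring-closing metathesis of allylic methacrylates to 3-methylfuran-2(5H)-ones with N-heterocyclic-carbene ruthenium catalysts. One ring is closed, the five-membered unsaturated lactone, by intramolecular metathesis between a monosubstituted and a 1,1-disubstituted alkene, driven by ethylene release and conjugation in the product. No stereocentre is created; C5 lies outside the reacting carbons and should keep its configuration, and the planar C3 formed here is what later lets C5 set the tertiary carbinol. The step needs chemoselectivity among three alkenes and ring closure over oligomerisation: the trisubstituted allylic silyl ether alkene is too hindered to load the catalyst and could only close a cyclobutene, and high dilution with heating (to populate the reactive ester rotamer) favours the intramolecular path.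

Step 8
Reactants: 13 (5R)-5-[(2E)-4-{[tert-butyl(dimethyl)silyl]oxy}-2-methylbut-2-en-1-yl]-3-methylfuran-2(5H)-one
Product: 14 (3RS,5S)-5-[(2E)-4-{[tert-butyl(dimethyl)silyl]oxy}-2-methylbut-2-en-1-yl]-3-methyloxolan-2-one
Conditions: [(Ph3P)CuH]6 (5 mol %), PhSiH3 (1.2 equiv), t-BuOH (1.5 equiv), toluene, rt
Reagents that add atoms: none
Why: Copper hydride conjugate reduction (Stryker reduction) delivers hydride only to the β-carbon of the conjugated lactone, so the isolated trisubstituted alkene, the silyl ether and the lactone carbonyl should be left alone; the C5 descriptor changes from R to S by priority only.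

Step 9
Reactants: 14 (3RS,5S)-5-[(2E)-4-{[tert-butyl(dimethyl)silyl]oxy}-2-methylbut-2-en-1-yl]-3-methyloxolan-2-one
Product: 16 (3R,5R)-5-[(2E)-4-{[tert-butyl(dimethyl)silyl]oxy}-2-methylbut-2-en-1-yl]-3-hydroxy-3-methyloxolan-2-one, via potassium lactone enolate 15 (not isolated)
Conditions: KN(SiMe3)2 (1.2 equiv), THF, −78 °C; 2-(phenylsulfonyl)-3-phenyloxaziridine (1.5 equiv), −78 °C; aq. NH4Cl
Reagents that add atoms: 2-(phenylsulfonyl)-3-phenyloxaziridine, O=S(=O)(c1ccccc1)N1OC1c1ccccc1
Why: Davis oxidation of the planar lactone enolate, in which the bulky N-sulfonyloxaziridine should transfer oxygen to C3 on the ring face opposite the C5 side chain (1,3-induction), placing OH trans and CH3 cis to that chain (3R) from either epimer of 14.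

Step 10
Reactants: 16 (3R,5R)-5-[(2E)-4-{[tert-butyl(dimethyl)silyl]oxy}-2-methylbut-2-en-1-yl]-3-hydroxy-3-methyloxolan-2-one
Product: 17 (3R,5R)-3-hydroxy-5-[(2E)-4-hydroxy-2-methylbut-2-en-1-yl]-3-methyloxolan-2-one
Conditions: HF·pyridine, pyridine, THF, 0 °C → rt
Reagents that add atoms: none
Why: Fluoride-driven cleavage of the primary silyl ether under buffered, non-basic conditions, so the lactone is not opened and the tertiary carbinol is not epimerised.

Step 11
Reactants: 17 (3R,5R)-3-hydroxy-5-[(2E)-4-hydroxy-2-methylbut-2-en-1-yl]-3-methyloxolan-2-one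
Product: 18 (3R,5S)-3-hydroxy-5-{[(2R,3R)-3-(hydroxymethyl)-2-methyloxiran-2-yl]methyl}-3-methyloxolan-2-one
Conditions: Ti(OiPr)4 (1.0 equiv), D-(−)-diethyl tartrate (1.2 equiv), t-BuOOH (2.0 equiv, anhydrous in isooctane), 4 Å MS, CH2Cl2, −20 °C; aq. tartaric acid
Reagents that add atoms: tert-butyl hydroperoxide, CC(C)(C)OO
Why: Katsuki–Sharpless asymmetric epoxidation: the primary allylic alkoxide binds the titanium tartrate complex, and D-(−)-tartrate directs oxygen to the alkene face that gives the (2R,3R)-oxirane of an E-3-methylalk-2-en-1-ol, overriding the remote C5 centre (whose descriptor becomes S by priority only).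

Step 12
Reactants: 18 (3R,5S)-3-hydroxy-5-{[(2R,3R)-3-(hydroxymethyl)-2-methyloxiran-2-yl]methyl}-3-methyloxolan-2-one; 19 7-hydroxy-8-methoxy-2H-chromen-2-one
Product: 20 7-{[(2R,3R)-3-{[(2S,4R)-4-hydroxy-4-methyl-5-oxooxolan-2-yl]methyl}-3-methyloxiran-2-yl]methoxy}-8-methoxy-2H-chromen-2-one
Conditions: PPh3 (1.3 equiv), DIAD (1.3 equiv), THF, 0 °C → rt
Reagents that add atoms: none
Why: Mitsunobu etherification, in which the acidic phenol displaces the primary oxyphosphonium at CH2 (no stereocentre involved) while the tertiary hydroxyl, the oxirane and both lactones should stay intact.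

**Compound list**

1 | (R)-epichlorohydrin | ClC[C@H]1CO1 | starting material
2 | (trimethylsilyl)acetylene | C#C[Si](C)(C)C | starting material
3 | lithium (trimethylsilyl)acetylide | [Li]C#C[Si](C)(C)C | intermediate
4 | (2R)-1-chloro-5-(trimethylsilyl)pent-4-yn-2-ol | ClC[C@H](O)CC#C[Si](C)(C)C | intermediate
5 | (2R)-2-[3-(trimethylsilyl)prop-2-yn-1-yl]oxirane | C1[C@H](O1)CC#C[Si](C)(C)C | intermediate
6 | (3R)-6-(trimethylsilyl)hex-1-en-5-yn-3-ol | C=C[C@H](O)CC#C[Si](C)(C)C | intermediate
7 | (3R)-hex-1-en-5-yn-3-ol | C=C[C@H](O)CC#C | intermediate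
8 | dimethylaluminium alkoxide of (3R,5E)-6-(dimethylalumanyl)-5-methylhexa-1,5-dien-3-ol | C=C[C@H](O[Al](C)C)C/C(C)=C/[Al](C)C | intermediate
9 | (2E,5R)-3-methylhepta-2,6-diene-1,5-diol | C=C[C@H](O)C/C(C)=C/CO | intermediate
10 | (3R,5E)-7-{[tert-butyl(dimethyl)silyl]oxy}-5-methylhepta-1,5-dien-3-ol | C=C[C@H](O)C/C(C)=C/CO[Si](C)(C)C(C)(C)C | intermediate
11 | methacryloyl chloride | C=C(C)C(=O)Cl | starting material
12 | (3R,5E)-7-{[tert-butyl(dimethyl)silyl]oxy}-5-methylhepta-1,5-dien-3-yl 2-methylprop-2-enoate | C=C[C@H](OC(=O)C(C)=C)C/C(C)=C/CO[Si](C)(C)C(C)(C)C | intermediate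
13 | (5R)-5-[(2E)-4-{[tert-butyl(dimethyl)silyl]oxy}-2-methylbut-2-en-1-yl]-3-methylfuran-2(5H)-one | O=C1O[C@H](C/C(C)=C/CO[Si](C)(C)C(C)(C)C)C=C1C | intermediate
14 | (3RS,5S)-5-[(2E)-4-{[tert-butyl(dimethyl)silyl]oxy}-2-methylbut-2-en-1-yl]-3-methyloxolan-2-one (both C3 epimers) | O=C1O[C@H](C/C(C)=C/CO[Si](C)(C)C(C)(C)C)CC1C | intermediate
15 | potassium (5R)-5-[(2E)-4-{[tert-butyl(dimethyl)silyl]oxy}-2-methylbut-2-en-1-yl]-3-methyl-4,5-dihydrofuran-2-olate | [K+].[O-]C1=C(C)C[C@@H](C/C(C)=C/CO[Si](C)(C)C(C)(C)C)O1 | intermediate
16 | (3R,5R)-5-[(2E)-4-{[tert-butyl(dimethyl)silyl]oxy}-2-methylbut-2-en-1-yl]-3-hydroxy-3-methyloxolan-2-one | CC(C)(C)[Si](C)(C)OC/C=C(\C)C[C@@H]1C[C@@](C)(O)C(=O)O1 | intermediate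
17 | (3R,5R)-3-hydroxy-5-[(2E)-4-hydroxy-2-methylbut-2-en-1-yl]-3-methyloxolan-2-one | OC/C=C(\C)C[C@@H]1C[C@@](C)(O)C(=O)O1 | intermediate
18 | (3R,5S)-3-hydroxy-5-{[(2R,3R)-3-(hydroxymethyl)-2-methyloxiran-2-yl]methyl}-3-methyloxolan-2-one | OC[C@H]1O[C@]1(C)C[C@@H]2C[C@@](C)(O)C(=O)O2 | intermediate
19 | 7-hydroxy-8-methoxy-2H-chromen-2-one | COc1c(O)ccc2ccc(=O)oc12 | starting material
20 | 7-{[(2R,3R)-3-{[(2S,4R)-4-hydroxy-4-methyl-5-oxooxolan-2-yl]methyl}-3-methyloxiran-2-yl]methoxy}-8-methoxy-2H-chromen-2-one | COc1c(OC[C@H]2O[C@]2(C)C[C@@H]2C[C@@](C)(O)C(=O)O2)ccc2ccc(=O)oc12 | target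

**Step count and risks**

Total step count: 12. Longest linear sequence: 12 steps, from (R)-epichlorohydrin 1 to the target 20; compounds 2, 11 and 19 are purchased partners.

Steps most likely to fail:

1. Step 9. What may go wrong is weak facial discrimination when oxygen is transferred to the flat enolate (the C5 side chain is one CH2 removed from the ring), together with addition of the enolate to the sulfonyl imine by-product. The fallback sets out from butenolide 13 and bypasses steps 8 and 9. A Mukaiyama-type radical hydration (Mn(dpm)3 cat., PhSiH3, O2, i-PrOH/CH2Cl2, 0 °C) should transfer a hydrogen atom to C4 of the conjugated alkene and let O2 trap the tertiary C3 radical on the face away from the C5 substituent. This gives (3R,5R)-5-[(2E)-4-{[tert-butyl(dimethyl)silyl]oxy}-2-methylbut-2-en-1-yl]-3-hydroperoxy-3-methyloxolan-2-one F1, which P(OEt)3 reduces in the same flask, and the sequence comes back to the route at 16. The open point of this fallback is competition from the isolated trisubstituted alkene.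

2. Step 11. What may go wrong is sequestration of titanium by the chelating α-hydroxy lactone, which would erode tartrate control and slow turnover, and titanium alkoxide-mediated opening of the lactone. The fallback sets out from allylic alcohol 17. The Mitsunobu coupling with 19 (PPh3, DIAD, THF) is run first to give 7-({(2E)-4-[(2R,4R)-4-hydroxy-4-methyl-5-oxooxolan-2-yl]-3-methylbut-2-en-1-yl}oxy)-8-methoxy-2H-chromen-2-one F2. Its trisubstituted alkene is then epoxidised under reagent control by a Shi epoxidation (D-fructose-derived ketone catalyst, Oxone (2KHSO5·KHSO4·K2SO4), buffered MeCN/dimethoxymethane/water, 0 °C), whose spiro transition state should deliver the (2R,3R)-oxirane. This comes back to the route at the target 20.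

3. Step 4. What may go wrong is incomplete or regio-unselective methylalumination in the presence of the aluminium alkoxide and the vinyl group, and sluggish hydroxymethylation of the alanate. The fallback sets out from enynol 7. Double deprotonation (n-BuLi, 2.2 equiv, THF, −78 °C) and paraformaldehyde give (5R)-hept-6-en-2-yne-1,5-diol F3. Trans-hydroalumination directed by the propargylic alkoxide with NaAlH2(OCH2CH2OMe)2, followed by I2, gives (2Z,5R)-3-iodohepta-2,6-diene-1,5-diol F4. Me2CuLi (excess, Et2O, 0 °C) then replaces iodine by methyl with retention of alkene geometry, and the sequence comes back to the route at diol 9.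

Further compounds
F1 | step 9 | (3R,5R)-5-[(2E)-4-{[tert-butyl(dimethyl)silyl]oxy}-2-methylbut-2-en-1-yl]-3-hydroperoxy-3-methyloxolan-2-one | CC(C)(C)[Si](C)(C)OC/C=C(\C)C[C@@H]1C[C@@](C)(OO)C(=O)O1
F2 | step 11 | 7-({(2E)-4-[(2R,4R)-4-hydroxy-4-methyl-5-oxooxolan-2-yl]-3-methylbut-2-en-1-yl}oxy)-8-methoxy-2H-chromen-2-one | COc1c(OC/C=C(\C)C[C@@H]2C[C@@](C)(O)C(=O)O2)ccc2ccc(=O)oc12
F3 | step 4 | (5R)-hept-6-en-2-yne-1,5-diol | C=C[C@H](O)CC#CCO
F4 | step 4 | (2Z,5R)-3-iodohepta-2,6-diene-1,5-diol | C=C[C@H](O)C/C(I)=C/CO
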